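The diarylmethane is traced back to a bromine-free benzophenone, on which all three C–Br bonds are made in one electrolysis. This step exploits that every bromine site of the target, C5 of ring A (the ring carrying the two-carbon chain at C1 and the bridge carbon C7 at C6) and C5' and C6' of ring B, lies ortho or para to a catechol oxygen: with O4 and O4' free and O3 and O3' methylated, anodically generated bromine should go to these carbons only. The precursor is therefore the C7 ketone carrying these two free phenols, two methyl ethers and a 2-acetoxyethyl chain, assembled by Friedel–Crafts acylation; ketone reduction, demethylation and chemoselective sulfation follow.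

Key step: step 6

Remark: ring A carries the chain on C1, methoxy on C3, hydroxyl on C4 and C7 on C6, and ring B is bound to C7 through C1' with methoxy on C3' and hydroxyl on C4'; the target has no stereocentre and is taken as the free hydrogen sulfate drawn, so the last step ends with exchange of the ammonium counter-ion for a proton.

Step 1
Reactants: 1 homovanillyl alcohol [4-(2-hydroxyethyl)-2-methoxyphenol]
Product: 2 4-(2-acetoxyethyl)-2-methoxyphenyl acetate
Conditions: Ac2O (2.5 equiv), pyridine, DMAP (cat.), CH2Cl2, 0 °C → rt
Reagents that add atoms: acetic anhydride, CC(=O)OC(C)=O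
Why: Base-catalysed O-acylation should esterify both the phenol and the primary alcohol, which protects the chain and turns O4 into a weak director so that the C3 methoxy group alone steers the later acylation.

Step 2
Reactants: 3 vanillic acid (4-hydroxy-3-methoxybenzoic acid)
Product: 4 4-acetoxy-3-methoxybenzoic acid
Conditions: Ac2O (1.3 equiv), pyridine, 0 °C → rt; then H2O, dilute HCl
Reagents that add atoms: acetic anhydride, CC(=O)OC(C)=O
Why: O-acylation of the phenol should give the aryl acetate, and the aqueous acidic work-up returns the carboxylic acid in free form.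

Step 3
Reactants: 4 4-acetoxy-3-methoxybenzoic acid
Product: 5 4-acetoxy-3-methoxybenzoyl chloride
Conditions: (COCl)2 (1.3 equiv), DMF (cat.), CH2Cl2, 0 °C → rt
Reagents that add atoms: oxalyl chloride, O=C(Cl)C(=O)Cl
Why: Acid chloride formation through the chloroiminium species from DMF and oxalyl chloride should proceed under neutral, mild conditions that leave the aryl acetate intact.

Step 4
Reactants: 2 4-(2-acetoxyethyl)-2-methoxyphenyl acetate, 5 4-acetoxy-3-methoxybenzoyl chloride
Product: 6 2-[4-acetoxy-2-(4-acetoxy-3-methoxybenzoyl)-5-methoxyphenyl]ethyl acetate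
Conditions: AlCl3 (4.5 equiv), CH2Cl2, 0 °C → rt; ice, dilute HCl
Reagents that add atoms: none
Why: Friedel–Crafts acylation should place the acylium ion from 5 on ring A at C6, para to the C3 methoxy group (the only strong donor, since O4 is acetylated), and the ketone formed deactivates the product against a second acylation.

Step 5
Reactants: 6 2-[4-acetoxy-2-(4-acetoxy-3-methoxybenzoyl)-5-methoxyphenyl]ethyl acetate
Product: 7 2-[4-hydroxy-2-(4-hydroxy-3-methoxybenzoyl)-5-methoxyphenyl]ethyl acetate
Conditions: pyrrolidine (2.4 equiv), MeCN, 0 °C → rt; dilute HCl wash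
Reagents that add atoms: none
Why: Ester aminolysis should be chemoselective, because the two aryl acetates expel a phenoxide and react with the amine far faster than the primary alkyl acetate, which stays on the chain.

Step 6
Reactants: 7 2-[4-hydroxy-2-(4-hydroxy-3-methoxybenzoyl)-5-methoxyphenyl]ethyl acetate, 8 sodium bromide
Product: 9 2-[3-bromo-2-(2,3-dibromo-4-hydroxy-5-methoxybenzoyl)-4-hydroxy-5-methoxyphenyl]ethyl acetate
Conditions: NaBr (6 equiv), AcOH–H2O (4:1), divided cell (glass frit), graphite anode, Pt cathode, constant current 10 mA cm−2, 20 °C for the first 4 F mol−1, then 40 °C to about 6 F mol−1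
Reagents that add atoms: sodium bromide (compound 8), [Na+].[Br-]
Why: Bromide is oxidised at the anode to Br2 (with HOBr and AcOBr in equilibrium), which substitutes the arene by SEAr through Wheland intermediates, and the HBr released is re-oxidised, so each C–Br bond costs two electrons and the charge passed limits the bromine to three equivalents. The closest known reaction type is the indirect electrochemical bromination of phenols and aryl ethers with bromide salts, and the sites copy the chemical brominations of isovanillin (between hydroxyl and carbonyl, here C5) and of vanillin (ortho to hydroxyl, then para to methoxy, here C5' then C6'). No ring is closed and no stereocentre is formed. The first two bromines should enter at C5 and C5', the only open positions ortho or para to the free O4 and O4' hydroxyls. The third should enter ring B at C6', para to the O3' methoxy group that can stay coplanar with its ring, whereas ring A C2 and ring B C2' are ortho to a methoxy group and wedged between two substituents, ring A C2 facing the methyl group that the O4–H···O3 hydrogen bond turns towards it. The C7 carbonyl deactivates both rings enough for the reaction to stop at three bromines and keeps the bridge from oxidation to a quinone methide, and the chain acetate keeps the primary alcohol away from the oxidant.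

Step 7
Reactants: 9 2-[3-bromo-2-(2,3-dibromo-4-hydroxy-5-methoxybenzoyl)-4-hydroxy-5-methoxyphenyl]ethyl acetate
Product: 11 2-[3-bromo-2-(2,3-dibromo-4-hydroxy-5-methoxybenzyl)-4-hydroxy-5-methoxyphenyl]ethyl acetate, via diarylmethanol 10 (not isolated)
Conditions: Et3SiH (4 equiv), CF3CO2H–CH2Cl2 (1:1), CF3SO3H (0.1 equiv), 0 → 40 °C
Reagents that add atoms: none
Why: Kursanov–Parnes ionic hydrogenation should deliver hydride from the silane to the protonated ketone to give 10, which ionises to a diarylmethyl cation stabilised by the para donors O3 and O4' and takes up a second hydride, while the acetate keeps the chain oxygen from trapping that cation as an isochroman.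

Step 8
Reactants: 11 2-[3-bromo-2-(2,3-dibromo-4-hydroxy-5-methoxybenzyl)-4-hydroxy-5-methoxyphenyl]ethyl acetate
Product: 13 3-bromo-4-(2,3-dibromo-4,5-dihydroxybenzyl)-5-(2-hydroxyethyl)benzene-1,2-diol, via tetraphenol acetate 12 (not isolated)
Conditions: BBr3 (6 equiv), CH2Cl2, −78 → 0 °C; then MeOH, 0 → 50 °C; under argon
Reagents that add atoms: none
Why: Lewis acid ether cleavage should be fast at low temperature because each phenol first forms an aryloxydibromoborane that hands boron to the neighbouring methoxy oxygen before bromide removes the methyl group, and the HBr set free on methanol quench should then cleave the primary acetate by acid-catalysed transesterification.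

Step 9
Reactants: 13 3-bromo-4-(2,3-dibromo-4,5-dihydroxybenzyl)-5-(2-hydroxyethyl)benzene-1,2-diol
Product: 16 2-[3-bromo-2-(2,3-dibromo-4,5-dihydroxybenzyl)-4,5-dihydroxyphenyl]ethyl hydrogen sulfate, via bis(phenylboronate) 14 (not isolated), via sulfated bis(phenylboronate) 15 (not isolated)
Conditions: PhB(OH)2 (2.1 equiv), 4 Å molecular sieves, THF, 50 °C; then SO3·NMe3 (2 equiv), DMF, 40 °C; then H2O–MeOH, rt, Et2O wash; Dowex 50W (H+ form), 0 °C, freeze-drying
Reagents that add atoms: sulfur trioxide–trimethylamine complex, C[N+](C)(C)S(=O)(=O)[O-]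
Why: Boronic ester formation should tie both catechols up as five-membered cyclic phenylboronates, so that O-sulfation by the SO3–amine complex can only occur at the primary alcohol, after which water hydrolyses the labile boronates and the acid resin replaces the trimethylammonium ion by a proton.

Compound list
1 | homovanillyl alcohol, 4-(2-hydroxyethyl)-2-methoxyphenol | OCCc1ccc(O)c(OC)c1 | starting material
2 | 4-(2-acetoxyethyl)-2-methoxyphenyl acetate | CC(=O)OCCc1ccc(OC(C)=O)c(OC)c1 | intermediate
3 | vanillic acid, 4-hydroxy-3-methoxybenzoic acid | COc1cc(C(=O)O)ccc1O | starting material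
4 | 4-acetoxy-3-methoxybenzoic acid | COc1cc(C(=O)O)ccc1OC(C)=O | intermediate
5 | 4-acetoxy-3-methoxybenzoyl chloride | COc1cc(C(=O)Cl)ccc1OC(C)=O | intermediate
6 | 2-[4-acetoxy-2-(4-acetoxy-3-methoxybenzoyl)-5-methoxyphenyl]ethyl acetate | CC(=O)OCCc1cc(OC)c(OC(C)=O)cc1C(=O)c1ccc(OC(C)=O)c(OC)c1 | intermediate
7 | 2-[4-hydroxy-2-(4-hydroxy-3-methoxybenzoyl)-5-methoxyphenyl]ethyl acetate (precursor of the key step) | CC(=O)OCCc1cc(OC)c(O)cc1C(=O)c1ccc(O)c(OC)c1 | intermediate
8 | sodium bromide | [Na+].[Br-] | starting material
9 | 2-[3-bromo-2-(2,3-dibromo-4-hydroxy-5-methoxybenzoyl)-4-hydroxy-5-methoxyphenyl]ethyl acetate (product of the key step) | CC(=O)OCCc1cc(OC)c(O)c(Br)c1C(=O)c1cc(OC)c(O)c(Br)c1Br | intermediate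
10 | racemic 2-{3-bromo-2-[(2,3-dibromo-4-hydroxy-5-methoxyphenyl)(hydroxy)methyl]-4-hydroxy-5-methoxyphenyl}ethyl acetate (not isolated) | CC(=O)OCCc1cc(OC)c(O)c(Br)c1C(O)c1cc(OC)c(O)c(Br)c1Br | intermediate
11 | 2-[3-bromo-2-(2,3-dibromo-4-hydroxy-5-methoxybenzyl)-4-hydroxy-5-methoxyphenyl]ethyl acetate | CC(=O)OCCc1cc(OC)c(O)c(Br)c1Cc1cc(OC)c(O)c(Br)c1Br | intermediate
12 | 2-[3-bromo-2-(2,3-dibromo-4,5-dihydroxybenzyl)-4,5-dihydroxyphenyl]ethyl acetate (not isolated) | CC(=O)OCCc1cc(O)c(O)c(Br)c1Cc1cc(O)c(O)c(Br)c1Br | intermediate
13 | 3-bromo-4-(2,3-dibromo-4,5-dihydroxybenzyl)-5-(2-hydroxyethyl)benzene-1,2-diol | OCCc1cc(O)c(O)c(Br)c1Cc1cc(O)c(O)c(Br)c1Br | intermediate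
14 | bis(phenylboronate) of 13, both catechols closed as 2-phenyl-1,3,2-benzodioxaboroles, primary alcohol free (not isolated) | OCCc1cc2OB(c3ccccc3)Oc2c(Br)c1Cc1cc2OB(c3ccccc3)Oc2c(Br)c1Br | intermediate
15 | hydrogen sulfate of 14 at the primary oxygen (not isolated) | O=S(=O)(O)OCCc1cc2OB(c3ccccc3)Oc2c(Br)c1Cc1cc2OB(c3ccccc3)Oc2c(Br)c1Br | intermediate
16 | 2-[3-bromo-2-(2,3-dibromo-4,5-dihydroxybenzyl)-4,5-dihydroxyphenyl]ethyl hydrogen sulfate (CNP0136879.0) | O=S(=O)(O)OCCc1cc(O)c(O)c(Br)c1Cc1cc(O)c(O)c(Br)c1Br | target

Total step count: 9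
Longest linear sequence: 8 steps (from vanillic acid 3 through steps 2, 3, 4, 5, 6, 7, 8 and 9)

Steps most likely to fail

Step 6 (anodic tribromination). The third bromination is the slow one, so bromine may be diverted to ring A at C2, a fourth substitution may begin before the third is complete, or the para-alkylphenol of ring A may undergo ipso attack at C1 and oxidation along the chain. The fallback brominates ring B before the ketone is built, so that ring A only meets the easy ortho-to-hydroxyl bromination. Commercial 5-bromovanillin would be brominated at its 6-position (Br2, Fe powder, AcOH) to 2,3-dibromo-4-hydroxy-5-methoxybenzaldehyde F1, acetylated (Ac2O, pyridine) to 2,3-dibromo-4-formyl-6-methoxyphenyl acetate F2, oxidised under Pinnick conditions (NaClO2, NaH2PO4, 2-methyl-2-butene, tBuOH–H2O) to 4-acetoxy-2,3-dibromo-5-methoxybenzoic acid F3 and converted with oxalyl chloride and catalytic DMF into 4-acetoxy-2,3-dibromo-5-methoxybenzoyl chloride F4. The fallback sets out from compound 2, which would be acylated with this chloride (AlCl3, CH2Cl2) at C6 to give 2-[4-acetoxy-2-(4-acetoxy-2,3-dibromo-5-methoxybenzoyl)-5-methoxyphenyl]ethyl acetate F5. Pyrrolidine in MeCN would then free the two phenols to give 2-[2-(2,3-dibromo-4-hydroxy-5-methoxybenzoyl)-4-hydroxy-5-methoxyphenyl]ethyl acetate F6. One equivalent of bromine (the same electrolysis stopped at two faradays per mole, or N-bromosuccinimide in AcOH) should then enter ring A at C5, and the route is rejoined at compound 9.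

Step 9 (masked sulfation). The boronates may open partly in the sulfation medium, so that phenolic oxygens are sulfated as well, or the sulfate may be lost during the acidic ion exchange. The fallback uses isolable silyl protection; it sets out from compound 13 and returns at compound 16. All five hydroxyl groups would be silylated (tert-butyldimethylsilyl triflate, 2,6-lutidine, CH2Cl2) to the penta-O-silyl ether F7. The primary alkyl silyl ether alone would be cleaved with camphorsulfonic acid in MeOH–CH2Cl2 at 0 °C, since aryl silyl ethers resist mild acid, to give the tetra-O-aryl-silyl primary alcohol F8. SO3·pyridine in pyridine would give the silyl-protected hydrogen sulfate F9, and KF in MeOH would remove the four aryl silyl ethers without touching the sulfate.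

Step 7 (ionic hydrogenation). The first hydride transfer to the hindered, donor-stabilised protonated ketone may be slow, and forcing the acid may cause loss of bromine or acidolysis of the diarylmethane. The fallback splits the reduction into two stages; it sets out from compound 9 and returns at compound 11. BH3·SMe2 in THF (0 °C → rt), a neutral electrophilic hydride source that reduces ketones much faster than alkyl acetates, would give the diarylmethanol 10, isolated this time. The easily ionised alcohol would then be deoxygenated with Et3SiH and CF3CO2H in CH2Cl2 at 0 °C.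

Further compounds
F1 | step 6 | 2,3-dibromo-4-hydroxy-5-methoxybenzaldehyde | O=Cc1cc(OC)c(O)c(Br)c1Br
F2 | step 6 | 2,3-dibromo-4-formyl-6-methoxyphenyl acetate | CC(=O)Oc1c(OC)cc(C=O)c(Br)c1Br
F3 | step 6 | 4-acetoxy-2,3-dibromo-5-methoxybenzoic acid | CC(=O)Oc1c(OC)cc(C(=O)O)c(Br)c1Br
F4 | step 6 | 4-acetoxy-2,3-dibromo-5-methoxybenzoyl chloride | CC(=O)Oc1c(OC)cc(C(=O)Cl)c(Br)c1Br
F5 | step 6 | 2-[4-acetoxy-2-(4-acetoxy-2,3-dibromo-5-methoxybenzoyl)-5-methoxyphenyl]ethyl acetate | CC(=O)OCCc1cc(OC)c(OC(C)=O)cc1C(=O)c1cc(OC)c(OC(C)=O)c(Br)c1Br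
F6 | step 6 | 2-[2-(2,3-dibromo-4-hydroxy-5-methoxybenzoyl)-4-hydroxy-5-methoxyphenyl]ethyl acetate | CC(=O)OCCc1cc(OC)c(O)cc1C(=O)c1cc(OC)c(O)c(Br)c1Br
F7 | step 9 | penta-O-(tert-butyldimethylsilyl) ether of 13 | CC(C)(C)[Si](C)(C)OCCc1cc(O[Si](C)(C)C(C)(C)C)c(O[Si](C)(C)C(C)(C)C)c(Br)c1Cc1cc(O[Si](C)(C)C(C)(C)C)c(O[Si](C)(C)C(C)(C)C)c(Br)c1Br
F8 | step 9 | tetra-O-aryl-(tert-butyldimethylsilyl) ether of 13 with the primary alcohol free | OCCc1cc(O[Si](C)(C)C(C)(C)C)c(O[Si](C)(C)C(C)(C)C)c(Br)c1Cc1cc(O[Si](C)(C)C(C)(C)C)c(O[Si](C)(C)C(C)(C)C)c(Br)c1Br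
F9 | step 9 | hydrogen sulfate of F8 at the primary oxygen | O=S(=O)(O)OCCc1cc(O[Si](C)(C)C(C)(C)C)c(O[Si](C)(C)C(C)(C)C)c(Br)c1Cc1cc(O[Si](C)(C)C(C)(C)C)c(O[Si](C)(C)C(C)(C)C)c(Br)c1Br
F0 | step 7 | none | none
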